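The oxolane (O1, C2 bearing ring A, C3 bearing CH2OH, C4 bearing the ring B benzyl group, C5) is disconnected at C2–C3. C2 is a benzylic ether carbon; in the open chain it is an O1–CH2–ring A group whose two enantiotopic hydrogens lie 1,5 to C3. A chiral dirhodium carbene at C3 inserts into one of them, closing the ring and setting C2, with C3 following. The precursor is an achiral vinyldiazoacetate: diazo ester carbon C3 on an sp2 C4 that already carries the ring B benzylidene (ring B trans to C3) and the C5H2–O1–CH2–ring A arm. Hydrogenation anti to the C3 substituent then sets C4.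

Key step: step 9

Assumption: Rh2(DOSP)4 is used as the enantiomer that delivers the (2R) series shown; the sense of induction for this substrate has to be assigned on the first run.

Step 1
Reactants: 1 3-hydroxy-4,5-dimethoxybenzaldehyde
Product: 2 3-(benzyloxy)-4,5-dimethoxybenzaldehyde
Conditions: BnBr, K2CO3, DMF, rt
Reagents that add atoms: benzyl bromide, BrCc1ccccc1
Why: Williamson ether synthesis on the phenoxide, the only strong nucleophile in 1; benzyl is kept because it tolerates every later step and leaves in the final hydrogenation at no extra cost.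

Step 2
Reactants: 2 3-(benzyloxy)-4,5-dimethoxybenzaldehyde, 3 methyl acrylate
Product: 4 methyl 2-{[3-(benzyloxy)-4,5-dimethoxyphenyl](hydroxy)methyl}prop-2-enoate (racemic)
Conditions: DABCO (1 equiv), methyl acrylate (excess), MeOH, rt, several days
Reagents that add atoms: none
Why: Morita–Baylis–Hillman reaction, slow for this electron-rich aldehyde but free of competing pathways under protic acceleration; the carbinol stereocentre forms racemic and is erased in step 3.

Step 3
Reactants: 4 methyl 2-{[3-(benzyloxy)-4,5-dimethoxyphenyl](hydroxy)methyl}prop-2-enoate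
Product: 5 methyl (2Z)-3-[3-(benzyloxy)-4,5-dimethoxyphenyl]-2-(bromomethyl)prop-2-enoate
Conditions: PBr3 (0.4 equiv), CH2Cl2, 0 °C
Reagents that add atoms: phosphorus tribromide, BrP(Br)Br
Why: Bromination with allylic transposition (SN2' type) of a Morita–Baylis–Hillman alcohol, which gives the conjugated primary bromide with the aryl group trans to the ester, the thermodynamically preferred geometry that all later steps carry forward.

Step 4
Reactants: 5 methyl (2Z)-3-[3-(benzyloxy)-4,5-dimethoxyphenyl]-2-(bromomethyl)prop-2-enoate, 6 (3,4,5-trimethoxyphenyl)methanol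
Product: 8 methyl (2E)-3-[3-(benzyloxy)-4,5-dimethoxyphenyl]-2-{[(3,4,5-trimethoxybenzyl)oxy]methyl}prop-2-enoate, via sodium alkoxide 7 (not isolated)
Conditions: 6, NaH, THF/DMF, 0 °C; then 5, −20 °C → rt
Reagents that add atoms: none
Why: Williamson etherification in which the pre-formed alkoxide displaces the primary allylic bromide by SN2 faster than it can attack the hindered aryl-bearing carbon or the ester, so the alkene geometry is untouched (E only because the priorities change).

Step 5
Reactants: 8 methyl (2E)-3-[3-(benzyloxy)-4,5-dimethoxyphenyl]-2-{[(3,4,5-trimethoxybenzyl)oxy]methyl}prop-2-enoate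
Product: 9 (2Z)-3-[3-(benzyloxy)-4,5-dimethoxyphenyl]-2-{[(3,4,5-trimethoxybenzyl)oxy]methyl}prop-2-en-1-ol
Conditions: i-Bu2AlH (2.5 equiv), CH2Cl2, −78 → 0 °C; aq. potassium sodium tartrate
Reagents that add atoms: none
Why: 1,2-Reduction of an enoate to the allylic alcohol with i-Bu2AlH, which leaves the trisubstituted alkene, its geometry and both benzyl-type ethers intact.

Step 6
Reactants: 9 (2Z)-3-[3-(benzyloxy)-4,5-dimethoxyphenyl]-2-{[(3,4,5-trimethoxybenzyl)oxy]methyl}prop-2-en-1-ol
Product: 10 (2E)-3-[3-(benzyloxy)-4,5-dimethoxyphenyl]-2-{[(3,4,5-trimethoxybenzyl)oxy]methyl}prop-2-en-1-yl methyl carbonate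
Conditions: ClCO2Me, pyridine, CH2Cl2, 0 °C
Reagents that add atoms: methyl chloroformate, COC(=O)Cl
Why: Acylation of the primary allylic alcohol to its methyl carbonate, the leaving group that palladium ionises cleanly and that supplies its own methoxide in step 7.

Step 7
Reactants: 10 (2E)-3-[3-(benzyloxy)-4,5-dimethoxyphenyl]-2-{[(3,4,5-trimethoxybenzyl)oxy]methyl}prop-2-en-1-yl methyl carbonate
Product: 11 methyl (3Z)-4-[3-(benzyloxy)-4,5-dimethoxyphenyl]-3-{[(3,4,5-trimethoxybenzyl)oxy]methyl}but-3-enoate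
Conditions: Pd(OAc)2 (5 mol %), PPh3 (20 mol %), CO (10 bar), THF, 50 °C
Reagents that add atoms: carbon monoxide, [C-]#[O+]
Why: Tsuji-type decarboxylative alkoxycarbonylation in which zerovalent palladium (from Pd(OAc)2 and PPh3) ionises the carbonate to a syn-aryl π-allyl complex with loss of CO2, CO inserts at the unhindered CH2 terminus and the released methoxide captures the acyl palladium, so ring B stays trans to the new CH2CO2Me arm.

Step 8
Reactants: 11 methyl (3Z)-4-[3-(benzyloxy)-4,5-dimethoxyphenyl]-3-{[(3,4,5-trimethoxybenzyl)oxy]methyl}but-3-enoate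
Product: 12 methyl (3Z)-4-[3-(benzyloxy)-4,5-dimethoxyphenyl]-2-diazo-3-{[(3,4,5-trimethoxybenzyl)oxy]methyl}but-3-enoate
Conditions: p-ABSA (1.2 equiv), DBU (1.3 equiv), MeCN, 0 °C; cold work-up, used at once
Reagents that add atoms: 4-acetamidobenzenesulfonyl azide (p-ABSA), CC(=O)Nc1ccc(cc1)S(=O)(=O)N=[N+]=[N-]
Why: Regitz diazo transfer through the dienolate of the ester- and alkene-activated methylene, which attacks the sulfonyl azide at the α-carbon without disturbing the alkene geometry; the product is kept cold and used at once because vinyl diazo compounds slowly close to pyrazoles.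

Step 9
Reactants: 12 methyl (3Z)-4-[3-(benzyloxy)-4,5-dimethoxyphenyl]-2-diazo-3-{[(3,4,5-trimethoxybenzyl)oxy]methyl}but-3-enoate
Product: 15 methyl (2R,3R,4Z)-4-[3-(benzyloxy)-4,5-dimethoxybenzylidene]-2-(3,4,5-trimethoxyphenyl)oxolane-3-carboxylate, via dirhodium vinylcarbene 13 (not isolated), via 2,3-cis ester 14 (not isolated)
Conditions: Rh2(DOSP)4 (1 mol %, the enantiomer that gives the (2R) product), PhCF3/2,2-dimethylbutane, 12 added over 2 h, −20 °C → rt; then DBU (0.1 equiv), 0 °C
Reagents that add atoms: none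
Why: Rh2(DOSP)4 displaces N2 from 12 to give the donor/acceptor carbene 13 at C3 (styryl donor, ester acceptor); as the neighbouring C4 is sp2 and carries no hydrogen, no 1,2-hydride migration can quench it, and it inserts into a benzylic O1–CH2 hydrogen through a concerted, hydride-transfer-like three-centre transition state that makes C2–C3. The closest known reaction type is the dirhodium tetracarboxylate-catalysed enantioselective intramolecular C–H insertion of aryl- and vinyldiazoacetates at benzylic ether methylenes. The oxolane, the only ring formed, closes by 1,5-insertion (carbene carbon to the carbon four atoms on, through C4, C5 and O1), the ring size rhodium carbenes prefer. C2 (R) is fixed by the chiral sulfonylprolinate ligands, which select one of the two enantiotopic hydrogens, whereas C3 forms under kinetic control, most likely with the ester syn to ring A (14), and is then relaxed by catalytic DBU to the 2,3-trans ester 15, because C3–H is both α to the ester and allylic and its dienolate reprotonates fastest at C3. The step needs site selectivity for this one CH2 over ring B, ring A, the methoxy groups and the phenol benzyl ether: the Z alkene holds ring B trans to C3 and out of reach, activation by both O1 and ring A plus the 1,5 geometry make the chosen C–H the most hydridic one within range, and slow addition at low concentration suppresses intermolecular attack on the remote O-benzyl CH2.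

Step 10
Reactants: 15 methyl (2R,3R,4Z)-4-[3-(benzyloxy)-4,5-dimethoxybenzylidene]-2-(3,4,5-trimethoxyphenyl)oxolane-3-carboxylate
Product: 16 {(2R,3S,4Z)-4-[3-(benzyloxy)-4,5-dimethoxybenzylidene]-2-(3,4,5-trimethoxyphenyl)oxolan-3-yl}methanol
Conditions: i-Bu2AlH (3 equiv), CH2Cl2, −78 → 0 °C; aq. potassium sodium tartrate
Reagents that add atoms: none
Why: Ester-to-alcohol reduction with Lewis acidic, non-basic i-Bu2AlH, so the doubly activated C3–H is not enolised; removing the ester before the palladium step locks C3 (its descriptor changes from R to S through priority only).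

Step 11
Reactants: 16 {(2R,3S,4Z)-4-[3-(benzyloxy)-4,5-dimethoxybenzylidene]-2-(3,4,5-trimethoxyphenyl)oxolan-3-yl}methanol
Product: 17 {(2R,3S,4S)-4-(3-hydroxy-4,5-dimethoxybenzyl)-2-(3,4,5-trimethoxyphenyl)oxolan-3-yl}methanol
Conditions: H2 (1 atm), 10% Pd/C, EtOAc, rt
Reagents that add atoms: none
Why: Heterogeneous catalytic hydrogenation with concurrent hydrogenolysis of the phenolic benzyl ether, in which H2 adds syn to the benzylidene from the face opposite the adjacent C3 hydroxymethyl group (the nearer of the two ring substituents), so benzyl and hydroxymethyl end cis and C4 is set S.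

Compound list
1 | 3-hydroxy-4,5-dimethoxybenzaldehyde | COc1cc(C=O)cc(O)c1OC | starting material
2 | 3-(benzyloxy)-4,5-dimethoxybenzaldehyde | COc1cc(C=O)cc(OCc2ccccc2)c1OC | intermediate
3 | methyl acrylate | C=CC(=O)OC | starting material
4 | methyl 2-{[3-(benzyloxy)-4,5-dimethoxyphenyl](hydroxy)methyl}prop-2-enoate (racemic) | COC(=O)C(=C)C(O)c1cc(OC)c(OC)c(OCc2ccccc2)c1 | intermediate
5 | methyl (2Z)-3-[3-(benzyloxy)-4,5-dimethoxyphenyl]-2-(bromomethyl)prop-2-enoate | COC(=O)/C(CBr)=C/c1cc(OC)c(OC)c(OCc2ccccc2)c1 | intermediate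
6 | (3,4,5-trimethoxyphenyl)methanol | COc1cc(CO)cc(OC)c1OC | starting material
7 | sodium (3,4,5-trimethoxyphenyl)methanolate (not isolated) | [Na+].[O-]Cc1cc(OC)c(OC)c(OC)c1 | intermediate
8 | methyl (2E)-3-[3-(benzyloxy)-4,5-dimethoxyphenyl]-2-{[(3,4,5-trimethoxybenzyl)oxy]methyl}prop-2-enoate | COC(=O)/C(COCc1cc(OC)c(OC)c(OC)c1)=C/c1cc(OC)c(OC)c(OCc2ccccc2)c1 | intermediate
9 | (2Z)-3-[3-(benzyloxy)-4,5-dimethoxyphenyl]-2-{[(3,4,5-trimethoxybenzyl)oxy]methyl}prop-2-en-1-ol | OC/C(COCc1cc(OC)c(OC)c(OC)c1)=C/c1cc(OC)c(OC)c(OCc2ccccc2)c1 | intermediate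
10 | (2E)-3-[3-(benzyloxy)-4,5-dimethoxyphenyl]-2-{[(3,4,5-trimethoxybenzyl)oxy]methyl}prop-2-en-1-yl methyl carbonate | COC(=O)OC/C(COCc1cc(OC)c(OC)c(OC)c1)=C/c1cc(OC)c(OC)c(OCc2ccccc2)c1 | intermediate
11 | methyl (3Z)-4-[3-(benzyloxy)-4,5-dimethoxyphenyl]-3-{[(3,4,5-trimethoxybenzyl)oxy]methyl}but-3-enoate | COC(=O)C/C(COCc1cc(OC)c(OC)c(OC)c1)=C/c1cc(OC)c(OC)c(OCc2ccccc2)c1 | intermediate
12 | methyl (3Z)-4-[3-(benzyloxy)-4,5-dimethoxyphenyl]-2-diazo-3-{[(3,4,5-trimethoxybenzyl)oxy]methyl}but-3-enoate (key-step precursor) | COC(=O)C(=[N+]=[N-])/C(COCc1cc(OC)c(OC)c(OC)c1)=C/c1cc(OC)c(OC)c(OCc2ccccc2)c1 | intermediate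
13 | dirhodium vinylcarbene of 12 (not isolated; drawn with the carbene carbon on one Rh, second Rh and ligands omitted) | COC(=O)C(=[Rh])/C(COCc1cc(OC)c(OC)c(OC)c1)=C/c1cc(OC)c(OC)c(OCc2ccccc2)c1 | intermediate
14 | methyl (2R,3S,4Z)-4-[3-(benzyloxy)-4,5-dimethoxybenzylidene]-2-(3,4,5-trimethoxyphenyl)oxolane-3-carboxylate (2,3-cis ester, not isolated) | COC(=O)[C@@H]1[C@H](c2cc(OC)c(OC)c(OC)c2)OC/C1=C\c1cc(OC)c(OC)c(OCc2ccccc2)c1 | intermediate
15 | methyl (2R,3R,4Z)-4-[3-(benzyloxy)-4,5-dimethoxybenzylidene]-2-(3,4,5-trimethoxyphenyl)oxolane-3-carboxylate (2,3-trans ester, key-step product) | COC(=O)[C@H]1[C@H](c2cc(OC)c(OC)c(OC)c2)OC/C1=C\c1cc(OC)c(OC)c(OCc2ccccc2)c1 | intermediate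
16 | {(2R,3S,4Z)-4-[3-(benzyloxy)-4,5-dimethoxybenzylidene]-2-(3,4,5-trimethoxyphenyl)oxolan-3-yl}methanol | OC[C@H]1[C@H](c2cc(OC)c(OC)c(OC)c2)OC/C1=C\c1cc(OC)c(OC)c(OCc2ccccc2)c1 | intermediate
17 | {(2R,3S,4S)-4-(3-hydroxy-4,5-dimethoxybenzyl)-2-(3,4,5-trimethoxyphenyl)oxolan-3-yl}methanol (2,3-trans, 3,4-cis) | COc1cc(C[C@@H]2CO[C@@H](c3cc(OC)c(OC)c(OC)c3)[C@@H]2CO)cc(O)c1OC | target

Total step count: 11.
Longest linear sequence: 11 steps (1 to 17); 3 and 6 are bought and enter at steps 2 and 4.

Steps most likely to fail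

1. Step 9. Three processes can defeat it. The vinyl diazo unit of 12 may close to a pyrazole, or the carbene to a cyclopropene, before the benzylic hydrogen is reached. The ligands may discriminate poorly between the two enantiotopic hydrogens. In the DBU stage, γ-reprotonation of the dienolate may move the exocyclic alkene into conjugation with the ester and erase C3. Within the same approach the first variation is Rh2(PTAD)4 of the appropriate hand and a shorter, colder base stage. Fallback (sets out from 11, comes back at 15): stereocontrol is moved from the catalyst to a covalently bound auxiliary, which also turns every stereoisomer into a separable diastereomer. Ester 11 is saponified (LiOH, THF/H2O, 0 °C) to the butenoic acid F1. F1 is coupled (EDC, DMAP, CH2Cl2) with 2-hydroxy-1-(pyrrolidin-1-yl)propan-1-one (of the enantiomeric series that gives 15) to the lactamide ester F2. Diazo transfer (p-ABSA, DBU, MeCN, 0 °C) gives the diazo lactamide ester F3. Insertion with the matched enantiomer of Rh2(DOSP)4 gives the oxolane lactamide ester F4, which is purified as one diastereomer. K2CO3 in MeOH at 0 °C exchanges the activated ester for methyl, lets C3 settle trans, and returns the material as 15.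

2. Step 11. H2 has to arrive on the face that also carries ring A (1,3 to C4), so facial selectivity may be poor. Palladium may also shift the alkene into the ring, or cleave the allylic C5–O1 or benzylic C2–O1 bond. Fallback (sets out from 16, comes back at 17): steric steering by a large group on the C3 arm. Alcohol 16 is silylated (t-BuPh2SiCl, imidazole, DMF) to the silyl ether F5, whose bulky CH2OSi group blocks its own face more strongly. Hydrogenation (H2, Pd/C, EtOAc) gives the saturated silyl ether phenol F6. Bu4NF in THF removes the silyl group to give 17.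

3. Step 7. The π-allyl palladium intermediate may interconvert its syn and anti forms at the aryl terminus and lose the Z geometry, or be captured by methoxide before CO inserts. Fallback (sets out from 8, comes back at 11): Arndt–Eistert homologation, which never passes through an allyl metal species. Ester 8 is saponified (LiOH, THF/H2O) to the acrylic acid F7. Oxalyl chloride with catalytic DMF gives the acid chloride F8. Diazomethane (2 equiv, Et2O, 0 °C) gives the diazoketone F9. Wolff rearrangement (PhCO2Ag cat., Et3N, MeOH, rt) through the vinylketene gives the β,γ-unsaturated methyl ester 11 with the alkene untouched.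

Further compounds
F1 | step 9 | (3Z)-4-[3-(benzyloxy)-4,5-dimethoxyphenyl]-3-{[(3,4,5-trimethoxybenzyl)oxy]methyl}but-3-enoic acid | OC(=O)C/C(COCc1cc(OC)c(OC)c(OC)c1)=C/c1cc(OC)c(OC)c(OCc2ccccc2)c1
F2 | step 9 | 1-oxo-1-(pyrrolidin-1-yl)propan-2-yl (3Z)-4-[3-(benzyloxy)-4,5-dimethoxyphenyl]-3-{[(3,4,5-trimethoxybenzyl)oxy]methyl}but-3-enoate (structures F2–F4 do not show the hand of the lactamide auxiliary) | CC(OC(=O)C/C(COCc1cc(OC)c(OC)c(OC)c1)=C/c1cc(OC)c(OC)c(OCc2ccccc2)c1)C(=O)N1CCCC1
F3 | step 9 | 1-oxo-1-(pyrrolidin-1-yl)propan-2-yl (3Z)-4-[3-(benzyloxy)-4,5-dimethoxyphenyl]-2-diazo-3-{[(3,4,5-trimethoxybenzyl)oxy]methyl}but-3-enoate | CC(OC(=O)C(=[N+]=[N-])/C(COCc1cc(OC)c(OC)c(OC)c1)=C/c1cc(OC)c(OC)c(OCc2ccccc2)c1)C(=O)N1CCCC1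
F4 | step 9 | 1-oxo-1-(pyrrolidin-1-yl)propan-2-yl (2R,3R,4Z)-4-[3-(benzyloxy)-4,5-dimethoxybenzylidene]-2-(3,4,5-trimethoxyphenyl)oxolane-3-carboxylate | CC(OC(=O)[C@H]1[C@H](c2cc(OC)c(OC)c(OC)c2)OC/C1=C\c1cc(OC)c(OC)c(OCc2ccccc2)c1)C(=O)N1CCCC1
F5 | step 11 | tert-butyl({(2R,3S,4Z)-4-[3-(benzyloxy)-4,5-dimethoxybenzylidene]-2-(3,4,5-trimethoxyphenyl)oxolan-3-yl}methoxy)diphenylsilane | CC(C)(C)[Si](OC[C@H]1[C@H](c2cc(OC)c(OC)c(OC)c2)OC/C1=C\c1cc(OC)c(OC)c(OCc2ccccc2)c1)(c1ccccc1)c1ccccc1
F6 | step 11 | 5-{[(3S,4S,5R)-4-({[tert-butyl(diphenyl)silyl]oxy}methyl)-5-(3,4,5-trimethoxyphenyl)oxolan-3-yl]methyl}-2,3-dimethoxyphenol | CC(C)(C)[Si](OC[C@H]1[C@H](c2cc(OC)c(OC)c(OC)c2)OC[C@H]1Cc1cc(OC)c(OC)c(O)c1)(c1ccccc1)c1ccccc1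
F7 | step 7 | (2E)-3-[3-(benzyloxy)-4,5-dimethoxyphenyl]-2-{[(3,4,5-trimethoxybenzyl)oxy]methyl}prop-2-enoic acid | OC(=O)/C(COCc1cc(OC)c(OC)c(OC)c1)=C/c1cc(OC)c(OC)c(OCc2ccccc2)c1
F8 | step 7 | (2E)-3-[3-(benzyloxy)-4,5-dimethoxyphenyl]-2-{[(3,4,5-trimethoxybenzyl)oxy]methyl}prop-2-enoyl chloride | ClC(=O)/C(COCc1cc(OC)c(OC)c(OC)c1)=C/c1cc(OC)c(OC)c(OCc2ccccc2)c1
F9 | step 7 | (3E)-4-[3-(benzyloxy)-4,5-dimethoxyphenyl]-1-diazo-3-{[(3,4,5-trimethoxybenzyl)oxy]methyl}but-3-en-2-one | [N-]=[N+]=CC(=O)/C(COCc1cc(OC)c(OC)c(OC)c1)=C/c1cc(OC)c(OC)c(OCc2ccccc2)c1
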